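**Retrosynthetic overview**
- The route rests on the C8(O)–C9H2–C10(O)(CH3) triad of the ten-membered carbocycle. An oxygen on C8, the C9 methylene and the oxygenated quaternary C10 form the retron of a 2-isoxazoline bridging C8 and C10, so C8–C9 and O–C10 are cut to a C8 nitrile oxide and a C1 isopropenyl ketone (C9=C10).
- Ring order: the γ-lactone first (auxiliary aldol at C6–C7, then lactonisation), then the ten-membered carbocycle and the bridging isoxazoline together in one cycloaddition.
- C1–C6 with the Z C4=C5 alkene come from neryl acetate, C7/C8/C11/C12 from a succinate imide, and C9/C10/C14 from 2-bromopropene added to a C1 aldehyde.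
- C13 is carried from step 8 as a C11 phosphonate, because lactone enolate chemistry is not possible once the C1 ketone exists; after the cycloaddition follow N–O cleavage, C10-hydroxyl-directed C8 reduction, angeloylation and olefination with formaldehyde.

Key step: step 13

**Remarks on the chemistry**
- Positions are numbered as in the target: C1 ketone, C4 methyl-bearing, C6 lactone O–CH, C7, C8 ester O–CH, C9, C10 carbinol; lactone C11, C12, C13; C14 is the C10 methyl. The target is (4Z,6R,7R,8R,10S).
- Assumption: C11 in 16–28 and C1 in 19 are carried as epimer mixtures, since both centres are erased later, and their SMILES leave these centres open. The aldoxime is drawn E; its geometry is lost in the nitrile oxide.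

**Route**

Step 1
Reactants: 1 neryl acetate
Product: 3 (4Z)-6-acetoxy-4-methylhex-4-enal, via epoxide 2 (not isolated)
Conditions: mCPBA, NaHCO3, CH2Cl2, 0 °C; then H5IO6, THF/H2O, 0 °C
Reagents that add atoms: mCPBA, O=C(OO)c1cccc(Cl)c1
Why: Prilezhaev epoxidation should select the electron-rich 6,7-alkene because the 2,3-alkene is deactivated by the allylic acetate, and periodic acid should hydrolyse and cleave the trisubstituted epoxide (Malaprade-type cleavage) to the C1 aldehyde without touching the Z alkene.

Step 2
Reactants: 3 (4Z)-6-acetoxy-4-methylhex-4-enal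
Product: 5 (2Z)-6,6-dimethoxy-3-methylhex-2-en-1-ol, via acetal acetate 4 (not isolated)
Conditions: HC(OMe)3, MeOH, PPTS (cat.), rt; then K2CO3, rt
Reagents that add atoms: trimethyl orthoformate, COC(OC)OC; methanol, CO
Why: Acid-catalysed acetalisation masks the C1 aldehyde, and carbonate-mediated transesterification in the same pot frees the allylic alcohol; neither operation affects the Z alkene.

Step 3
Reactants: 5 (2Z)-6,6-dimethoxy-3-methylhex-2-en-1-ol
Product: 6 (2Z)-6,6-dimethoxy-3-methylhex-2-enal
Conditions: Dess–Martin periodinane, NaHCO3, CH2Cl2, 0 °C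
Reagents that add atoms: none
Why: Dess–Martin oxidation under bicarbonate buffer should give the Z-enal without the acid that would hydrolyse the acetal or isomerise the enal to E.

Step 4
Reactants: 7 (S)-4-benzyloxazolidin-2-one; 8 methyl 4-chloro-4-oxobutanoate
Product: 9 methyl 4-[(4S)-4-benzyl-2-oxooxazolidin-3-yl]-4-oxobutanoate
Conditions: n-BuLi, THF, −78 °C; then 8, −78 to 0 °C
Reagents that add atoms: none
Why: N-Acylation of the lithiated oxazolidinone by the acid chloride, which is far more electrophilic than the methyl ester at low temperature.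

Step 5
Reactants: 9 methyl 4-[(4S)-4-benzyl-2-oxooxazolidin-3-yl]-4-oxobutanoate; 6 (2Z)-6,6-dimethoxy-3-methylhex-2-enal
Product: 12 trans-lactone imide (6R,7S), via boron enolate 10 (not isolated), via aldol adduct 11 (not isolated)
Conditions: Bu2BOTf, iPr2NEt, CH2Cl2, −78 to 0 °C; then 6, −78 to 0 °C; pH 7 buffer, MeOH, H2O2, 0 °C; then PPTS (cat.), CH2Cl2, rt
Reagents that add atoms: none
Why: Evans syn-aldol through the Zimmerman–Traxler chair of the Z boron enolate sets C6 and C7, the benzyl group of the (S)-auxiliary shielding one enolate face (the enolate is preformed so that no free boron triflate meets the acetal); the γ-hydroxy ester then closes to the γ-lactone (5-exo-trig acyl substitution), the syn aldol relationship becoming the 6,7-trans lactone.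

Step 6
Reactants: 12 trans-lactone imide
Product: 13 (4R,5R)-5-[(1Z)-5,5-dimethoxy-2-methylpent-1-en-1-yl]-4-(hydroxymethyl)oxolan-2-one
Conditions: NaBH4, THF/H2O (4:1), 0 °C; NH4Cl quench
Reagents that add atoms: none
Why: Borohydride reduction of the activated exocyclic imide carbonyl (reductive removal of the auxiliary) should give the C8 primary alcohol while the less electrophilic lactone survives; the cold quench keeps the C8 alkoxide from translactonising, and C7 is not epimerised.

Step 7
Reactants: 13 hydroxymethyl lactone
Product: 14 C8 tert-butyldimethylsilyl ether of 13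
Conditions: TBSCl, imidazole, CH2Cl2, 0 °C to rt
Reagents that add atoms: TBSCl, CC(C)(C)[Si](C)(C)Cl
Why: Standard silylation of the primary alcohol removes the only acidic proton other than the lactone α-CH2 before enolate chemistry.

Step 8
Reactants: 14 silyl ether lactone
Product: 16 C11 diethyl phosphonate of 14 (C11 epimers), via ketene acetal phosphate 15 (not isolated)
Conditions: LiN(iPr)2 (1.1 equiv), THF, −78 °C; ClP(O)(OEt)2; then LiN(iPr)2 (2.2 equiv), −78 °C to rt; AcOH
Reagents that add atoms: diethyl chlorophosphate, CCOP(=O)(Cl)OCC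
Why: O-Phosphorylation of the lactone enolate followed by base-induced 1,3 oxygen-to-carbon phosphoryl migration (vinyl phosphate to phosphonate rearrangement) should give the α-phosphono lactone, the latent C13 methylene; the lactone α-CH2 is the only enolisable site because C1 is an acetal and C8 a silyl ether.

Step 9
Reactants: 16 phosphonate acetal silyl ether
Product: 17 C8 alcohol with C1 aldehyde (phosphono lactone)
Conditions: 1 M aq. HCl, THF, 0 °C to rt
Reagents that add atoms: water, O
Why: Acid hydrolysis removes the dimethyl acetal and the primary silyl ether together; phosphonate, lactone and Z alkene are stable to dilute acid at room temperature.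

Step 10
Reactants: 17 hydroxy aldehyde; 18 2-bromopropene
Product: 19 C8 alcohol with C1 isopropenyl carbinol (C1 epimers)
Conditions: CrCl2 (4 equiv), NiCl2 (cat.), DMF, rt
Reagents that add atoms: none
Why: Nozaki–Hiyama–Kishi alkenylation: the alkenyl species of trivalent chromium adds only to the aldehyde and tolerates the lactone, the free hydroxyl and the acidic phosphonate C–H; this forms the C1–C10 bond.

Step 11
Reactants: 19 diol
Product: 20 C8 aldehyde with C1 isopropenyl ketone
Conditions: Dess–Martin periodinane (3 equiv), NaHCO3, CH2Cl2, 0 °C to rt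
Reagents that add atoms: none
Why: Dess–Martin oxidation converts the primary alcohol into the C8 aldehyde and the allylic carbinol into the enone in one operation; the buffer limits C7 epimerisation and β-elimination of the lactone carboxylate.

Step 12
Reactants: 20 keto aldehyde
Product: 21 C8 aldoxime with C1 isopropenyl ketone (key-step precursor)
Conditions: NH2OH·HCl (1.05 equiv), NaOAc, EtOH/H2O, 0 °C
Reagents that add atoms: hydroxylamine hydrochloride, NO.Cl
Why: Oxime condensation is much faster at the aldehyde than at the hindered, conjugated ketone, and acetate buffer at 0 °C should suppress conjugate addition and C7 epimerisation.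

Step 13
Reactants: 21 aldoxime
Product: 24 bridged isoxazoline (6R,7R,10S), via hydroximoyl chloride 22 (not isolated), via nitrile oxide 23 (not isolated)
Conditions: NCS, DMF, rt; then dilution into CH2Cl2 (about 1 mM), Et3N by syringe pump over 12 h, rt
Reagents that add atoms: none
Why: Proposed new method: NCS chlorinates the aldoxime and slow dehydrochlorination releases the C8 nitrile oxide, which should add in a concerted, asynchronous (3+2) fashion across the isopropenyl ketone, C8 bonding to the unsubstituted C9 and the oxide oxygen to the methyl- and acyl-bearing C10, the orientation general for 1,1-disubstituted and methacrylate-type dipolarophiles. The closest known reaction is the intramolecular nitrile oxide cycloaddition that gives bridged macrocyclic isoxazolines in larger rings; the ten-membered case is without direct precedent. The ten-membered carbocycle closes through the new C8–C9 bond by attack on the terminal alkene carbon, and the isoxazoline closes in the same event as a two-atom N–O bridge between C8 and C10 (bridged mode, bicyclo[7.2.1] skeleton). The new C10 centre is set by the face of the forming isoxazoline that the C1–C6 chain spans: the C7–C6 bond must stand roughly perpendicular to that plane, and placing H-7 instead of the phosphonate-bearing C11 next to the incoming C9 puts C1 on the face that gives the (10S) isomer, the trans-lactone and the Z C4=C5 alkene confining the chain to this loop. The step needs ring closure to outrun furoxan dimerisation, which slow dipole generation at high dilution addresses, and it needs the dipole to choose the enone over the trisubstituted C4=C5 alkene, which the much higher dipolarophilicity of the activated 1,1-disubstituted alkene secures. NCS with Et3N is used in place of aqueous hypochlorite so that the enone is not epoxidised and the C11–H is not chlorinated.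

Step 14
Reactants: 24 bridged isoxazoline
Product: 25 C8 ketone with C10 tertiary alcohol and C1 ketone (6R,7S,10S)
Conditions: Mo(CO)6, MeCN/H2O (15:1), 80 °C
Reagents that add atoms: water, O
Why: Reductive N–O cleavage by zerovalent molybdenum gives the β-hydroxy imine, which water hydrolyses to the C8 ketone; alkenes, lactone and phosphonate are untouched, C10 keeps its oxygen and configuration, and 25 is carried on at once to limit retro-aldol cleavage and β-elimination.

Step 15
Reactants: 25 β-hydroxy ketone
Product: 26 8,10-syn diol (6R,7R,8R,10S)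
Conditions: Et2BOMe, THF/MeOH (4:1), −78 °C; NaBH4, −78 °C; AcOH, then MeOH co-evaporation
Reagents that add atoms: none
Why: Narasaka–Prasad reduction: the boron chelate between the C10 alkoxide and the C8 carbonyl activates C8 over the hindered C1 ketone, and external hydride should give the 1,3-syn diol (8R); within the ten-membered ring only the syn diol fits a cis-bridged cyclic boronate, which reinforces this sense.

Step 16
Reactants: 26 syn diol; 27 angelic acid
Product: 28 8-O-angeloyl phosphono lactone
Conditions: 27, 2,4,6-Cl3C6H2COCl, Et3N, PhMe, rt; then 26, PhMe, 80 °C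
Reagents that add atoms: none
Why: Yamaguchi-type esterification through the mixed anhydride without DMAP avoids the amine-catalysed Z to E isomerisation to the tiglate; the secondary C8 hydroxyl is acylated while the tertiary C10 hydroxyl is not.

Step 17
Reactants: 28 angeloyl phosphono lactone; 29 formaldehyde
Product: 30 target CNP0345906.2
Conditions: aq. HCHO (37%), K2CO3, THF/H2O, 0 °C to rt
Reagents that add atoms: none
Why: Horner–Wadsworth–Emmons olefination of the α-phosphono lactone with formaldehyde under mild carbonate base installs the C11=C13 exo-methylene without touching the angelate or the tertiary ketol; the C11 stereocentre disappears.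

**Compound list**
1 | neryl acetate, (2Z)-3,7-dimethylocta-2,6-dien-1-yl acetate | CC(C)=CCC/C(C)=C\COC(C)=O | starting material
2 | 6,7-epoxyneryl acetate (racemic epoxide) | CC1(C)OC1CC/C(C)=C\COC(C)=O | intermediate
3 | (4Z)-6-acetoxy-4-methylhex-4-enal | O=CCC/C(C)=C\COC(C)=O | intermediate
4 | (2Z)-6,6-dimethoxy-3-methylhex-2-en-1-yl acetate | COC(OC)CC/C(C)=C\COC(C)=O | intermediate
5 | (2Z)-6,6-dimethoxy-3-methylhex-2-en-1-ol | COC(OC)CC/C(C)=C\CO | intermediate
6 | (2Z)-6,6-dimethoxy-3-methylhex-2-enal | COC(OC)CC/C(C)=C\C=O | intermediate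
7 | (S)-4-benzyloxazolidin-2-one | O=C1OC[C@H](Cc2ccccc2)N1 | starting material
8 | methyl 4-chloro-4-oxobutanoate | COC(=O)CCC(Cl)=O | starting material
9 | methyl 4-[(4S)-4-benzyl-2-oxooxazolidin-3-yl]-4-oxobutanoate | COC(=O)CCC(=O)N1C(=O)OC[C@@H]1Cc1ccccc1 | intermediate
10 | Z dibutylboron enolate of 9 | CCCCB(CCCC)O/C(=C\CC(=O)OC)N1C(=O)OC[C@@H]1Cc1ccccc1 | intermediate
11 | syn-aldol adduct, methyl (3S,4R,5Z)-3-[(4S)-4-benzyl-2-oxooxazolidine-3-carbonyl]-4-hydroxy-9,9-dimethoxy-6-methylnon-5-enoate | COC(=O)C[C@H](C(=O)N1C(=O)OC[C@@H]1Cc1ccccc1)[C@H](O)/C=C(/C)CCC(OC)OC | intermediate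
12 | trans-lactone imide, (4S)-4-benzyl-3-{[(2R,3S)-2-[(1Z)-5,5-dimethoxy-2-methylpent-1-en-1-yl]-5-oxooxolan-3-yl]carbonyl}oxazolidin-2-one | O=C1C[C@H](C(=O)N2C(=O)OC[C@@H]2Cc2ccccc2)[C@@H](/C=C(/C)CCC(OC)OC)O1 | intermediate
13 | (4R,5R)-5-[(1Z)-5,5-dimethoxy-2-methylpent-1-en-1-yl]-4-(hydroxymethyl)oxolan-2-one | O=C1C[C@H](CO)[C@@H](/C=C(/C)CCC(OC)OC)O1 | intermediate
14 | (4R,5R)-4-[(tert-butyldimethylsilyloxy)methyl]-5-[(1Z)-5,5-dimethoxy-2-methylpent-1-en-1-yl]oxolan-2-one | O=C1C[C@H](CO[Si](C)(C)C(C)(C)C)[C@@H](/C=C(/C)CCC(OC)OC)O1 | intermediate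
15 | ketene acetal phosphate of 14, diethyl 4,5-dihydrofuran-2-yl phosphate with the C4 and C5 substituents of 14 | CCOP(=O)(OCC)OC1=C[C@H](CO[Si](C)(C)C(C)(C)C)[C@@H](/C=C(/C)CCC(OC)OC)O1 | intermediate
16 | diethyl [(4R,5R)-4-[(tert-butyldimethylsilyloxy)methyl]-5-[(1Z)-5,5-dimethoxy-2-methylpent-1-en-1-yl]-2-oxooxolan-3-yl]phosphonate (C3 epimers) | O=C1C(P(=O)(OCC)OCC)[C@H](CO[Si](C)(C)C(C)(C)C)[C@@H](/C=C(/C)CCC(OC)OC)O1 | intermediate
17 | diethyl [(4R,5R)-4-(hydroxymethyl)-5-[(1Z)-2-methyl-5-oxopent-1-en-1-yl]-2-oxooxolan-3-yl]phosphonate | O=C1C(P(=O)(OCC)OCC)[C@H](CO)[C@@H](/C=C(/C)CCC=O)O1 | intermediate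
18 | 2-bromopropene | CC(Br)=C | starting material
19 | diethyl [(4R,5R)-5-[(1Z)-5-hydroxy-2,6-dimethylhepta-1,6-dien-1-yl]-4-(hydroxymethyl)-2-oxooxolan-3-yl]phosphonate (carbinol epimers) | O=C1C(P(=O)(OCC)OCC)[C@H](CO)[C@@H](/C=C(/C)CCC(O)C(C)=C)O1 | intermediate
20 | diethyl [(4S,5R)-5-[(1Z)-2,6-dimethyl-5-oxohepta-1,6-dien-1-yl]-4-formyl-2-oxooxolan-3-yl]phosphonate | O=C1C(P(=O)(OCC)OCC)[C@H](C=O)[C@@H](/C=C(/C)CCC(=O)C(C)=C)O1 | intermediate
21 | (E)-aldoxime of 20 at C8, trans-lactone with the C1 isopropenyl ketone side chain (key-step precursor) | O=C1C(P(=O)(OCC)OCC)[C@H](/C=N/O)[C@@H](/C=C(/C)CCC(=O)C(C)=C)O1 | intermediate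
22 | C8 hydroximoyl chloride of 21 | O=C1C(P(=O)(OCC)OCC)[C@H](/C(Cl)=N/O)[C@@H](/C=C(/C)CCC(=O)C(C)=C)O1 | intermediate
23 | C8 nitrile oxide | O=C1C(P(=O)(OCC)OCC)[C@H](C#[N+][O-])[C@@H](/C=C(/C)CCC(=O)C(C)=C)O1 | intermediate
24 | (4Z,6R,7R,10S) ten-membered carbocycle with C1 ketone, bridged at C8 and C10 by the isoxazoline (C8=N–O–C10), fused to the 6,7-trans lactone bearing the C11 diethyl phosphonate (key-step product) | CCOP(=O)(OCC)C1C(=O)O[C@@H]2/C=C(/C)CCC(=O)[C@]3(C)CC(=NO3)[C@@H]12 | intermediate
25 | (4Z,6R,7S,10S) 1,8-diketone with C10 tertiary alcohol, C11 phosphono lactone | CCOP(=O)(OCC)C1C(=O)O[C@@H]2/C=C(/C)CCC(=O)[C@@](C)(O)CC(=O)[C@@H]12 | intermediate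
26 | (4Z,6R,7R,8R,10S) 8,10-syn diol with C1 ketone, C11 phosphono lactone | CCOP(=O)(OCC)C1C(=O)O[C@@H]2/C=C(/C)CCC(=O)[C@@](C)(O)C[C@@H](O)[C@@H]12 | intermediate
27 | angelic acid, (Z)-2-methylbut-2-enoic acid | C/C=C(/C)C(=O)O | starting material
28 | 8-O-angeloyl derivative of 26 | CCOP(=O)(OCC)C1C(=O)O[C@@H]2/C=C(/C)CCC(=O)[C@@](C)(O)C[C@@H](OC(=O)/C(C)=C\C)[C@@H]12 | intermediate
29 | formaldehyde | C=O | starting material
30 | CNP0345906.2, (4Z,6R,7R,8R,10S) | C=C1C(=O)O[C@@H]2/C=C(/C)CCC(=O)[C@@](C)(O)C[C@@H](OC(=O)/C(C)=C\C)[C@@H]12 | target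

**Step count**
Total: 17 steps. Longest linear sequence: 16 steps (steps 1–3 and 5–17; step 4 prepares the imide).

**Steps most likely to fail**

Step 13. The ten-membered bridged closure may be outrun by dimerisation of the nitrile oxide to the furoxan, or the dipole may add to the other face of the alkene so that C10 forms with the opposite configuration. The fallback uses known reactions: the C8–C9–C10 unit is brought in as a 2-bromoallyl group and the ring is closed at C1–C10 by a Nozaki–Hiyama–Kishi reaction. It sets out from 16 and returns at 25. Selective desilylation of 16 (Bu4NF buffered with AcOH, THF) would give acetal alcohol F1, and Dess–Martin oxidation would give acetal aldehyde F2. Barbier allylation with 2,3-dibromopropene and indium powder in THF/H2O would give 2-bromoallyl carbinol F3 (C8 epimers, immaterial). Acetal hydrolysis (1 M HCl, THF) would free bromoallyl aldehyde F4. CrCl2 with catalytic NiCl2 in DMSO at high dilution would then close the ten-membered ring to macrocyclic exo-methylene diol F5, a closure established for medium carbocycles. Dess–Martin oxidation of both carbinols would give ene-dione F6, used at once. Mukaiyama-type hydration of its enone (Mn(dpm)3 cat., PhSiH3, O2, iPrOH; then P(OEt)3), in which a hydrogen atom adds to the methylene terminus and the tertiary C10 radical is oxygenated, would give 25. The C10 configuration would then rest on the ring conformation and would have to be assigned before going on.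

Step 15. Hydride may be delivered to the wrong face of the chelated C8 ketone, or the C1 ketone may be reduced alongside. The fallback sets out from 25 and returns at 28. Internal hydride delivery with Me4NBH(OAc)3 (MeCN/AcOH, −30 °C; Evans–Saksena reduction) favours the six-membered transfer from the boron-bound C10 alkoxide to C8 over the strained transfer to C1 and should give the 1,3-anti diol, 8-epi diol F7. Mitsunobu esterification of F7 with angelic acid 27 (PPh3, DIAD, PhMe, 0 °C to rt) would invert C8 and give 28 directly.

Step 16. The angeloyl group may isomerise to the tigloyl group during acyl transfer, or the C8 hydroxyl, which can sit as a hemiketal on the C1 ketone, may resist acylation. In the fallback the Z enoate is built on the ester by olefination; it sets out from 26 and returns at 30. The Horner–Wadsworth–Emmons reaction of 26 with formaldehyde (conditions of step 17) would first give exo-methylene lactone diol F8. Esterification of its C8 hydroxyl with 2-[bis(2,2,2-trifluoroethoxy)phosphoryl]propanoic acid (EDC, DMAP cat., CH2Cl2) would give phosphonopropionate F9. Still–Gennari olefination of F9 with acetaldehyde (KN(SiMe3)2, 18-crown-6, THF, −78 °C) would form the (Z)-2-methylbut-2-enoate and so the target 30.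

**Further compounds**
F1 | step 13 | acetal alcohol, 16 without the silyl group | O=C1C(P(=O)(OCC)OCC)[C@H](CO)[C@@H](/C=C(/C)CCC(OC)OC)O1
F2 | step 13 | acetal aldehyde, C8 aldehyde with the C1 dimethyl acetal | O=C1C(P(=O)(OCC)OCC)[C@H](C=O)[C@@H](/C=C(/C)CCC(OC)OC)O1
F3 | step 13 | 2-bromoallyl carbinol at C8 with the C1 dimethyl acetal (C8 epimers) | O=C1C(P(=O)(OCC)OCC)[C@H](C(O)CC(Br)=C)[C@@H](/C=C(/C)CCC(OC)OC)O1
F4 | step 13 | bromoallyl aldehyde, 2-bromoallyl carbinol at C8 with the free C1 aldehyde | O=C1C(P(=O)(OCC)OCC)[C@H](C(O)CC(Br)=C)[C@@H](/C=C(/C)CCC=O)O1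
F5 | step 13 | macrocyclic exo-methylene diol, ten-membered ring with C1 and C8 carbinols and C10=CH2 | CCOP(=O)(OCC)C1C(=O)O[C@@H]2/C=C(/C)CCC(O)C(=C)CC(O)[C@@H]12
F6 | step 13 | ene-dione, ten-membered ring with C1 and C8 ketones and C10=CH2 | CCOP(=O)(OCC)C1C(=O)O[C@@H]2/C=C(/C)CCC(=O)C(=C)CC(=O)[C@@H]12
F7 | step 15 | 8-epi diol, 8,10-anti diol (8S) | CCOP(=O)(OCC)C1C(=O)O[C@@H]2/C=C(/C)CCC(=O)[C@@](C)(O)C[C@H](O)[C@@H]12
F8 | step 16 | exo-methylene lactone diol, 8-deangeloyl target | C=C1C(=O)O[C@@H]2/C=C(/C)CCC(=O)[C@@](C)(O)C[C@@H](O)[C@@H]12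
F9 | step 16 | C8 2-[bis(2,2,2-trifluoroethoxy)phosphoryl]propanoate of F8 | C=C1C(=O)O[C@@H]2/C=C(/C)CCC(=O)[C@@](C)(O)C[C@@H](OC(=O)C(C)P(=O)(OCC(F)(F)F)OCC(F)(F)F)[C@@H]12
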